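**Plan**

1. Quinone ring numbering used here: C1(=O), C2(OMe), C3(OMe), C4(=O), C5(CH2–imidazole), C6(H). The retrosynthesis cuts, in this order: the C1 carbonyl oxygen (phenol oxidation), the exocyclic N–C bond to the dioxoimidazoline, the benzylic CH2–C5(imidazole) bond, the imidazole ring, and last the six-membered carbocycle through both of its future C=C bonds, C2=C3 and C5=C6.
2. Enabling feature: each half of the quinone ring is a three-carbon C–C(O)–C unit. C3(OMe)–C4(O)–C5 with the benzylic carbon on C5 is the C4–C3–C2–C1 chain of methyl 4-methoxyacetoacetate, a 1,3-dinucleophile as its bis-silyl dienol ether. C2–C1–C6 is an acyl/β-alkoxyvinyl 1,3-dielectrophile.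
3. The same event leaves O4 as a phenol ortho to the benzylic carbon and para to the unsubstituted C1. This phenol later opens the o-quinone methide for the C–C union and directs the final oxidation to C1.
4. Forward order: carbocycle by [3+3] cyclo-aromatization, imidazole ring built separately, the two joined at the benzylic carbon, dioxoimidazoline attached, quinone oxidation level set last.
5. Stereochemistry: the target has no stereocentre and no stereogenic double bond, so nothing has to be controlled.

Key step: step 2

Remark on the chemistry: diene 2 may be used as a mixture of geometric isomers, because both of its double bonds end up in the aromatic ring.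

**Route**

Step 1
Reactants: 1 methyl 4-methoxy-3-oxobutanoate
Product: 2 1,4-dimethoxy-1,3-bis(trimethylsilyloxy)buta-1,3-diene
Conditions: Me3SiOTf (2.2 equiv), Et3N (2.5 equiv), Et2O, 0 °C to rt
Reagents that add atoms: trimethylsilyl trifluoromethanesulfonate, C[Si](C)(C)OS(=O)(=O)C(F)(F)F
Why: Soft enolization and O-silylation of a β-keto ester with Me3SiOTf/Et3N should give the 1,3-bis(silyloxy)diene, the second silyl group entering after deprotonation at the methoxymethyl carbon, the only acidic position left.

Step 2
Reactants: 2 1,4-dimethoxy-1,3-bis(trimethylsilyloxy)buta-1,3-diene; 3 (E)-3-ethoxyprop-2-enoyl chloride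
Product: 5 methyl 2,4-dihydroxy-3-methoxybenzoate, via acyclic silyl ketene acetal 4 (not isolated)
Conditions: TiCl4 (1.1 equiv), CH2Cl2, −78 °C to 20 °C; then 1 M HCl
Reagents that add atoms: none
Why: TiCl4 activates acid chloride 3, which is attacked by the terminal, methoxy-bearing carbon of diene 2 (its most nucleophilic site), forming the bond that becomes C2=C3 of the quinone and leaving silyl ketene acetal 4; the ester-bearing carbon of 4 then adds to the TiCl4-complexed β-ethoxy enone carbon (intramolecular Mukaiyama–Michael addition, the bond that becomes C5=C6), and loss of ethoxide and of the last silyl group followed by enolization aromatizes the ring. The closest known reaction type is the Chan-type [3+3] cyclo-aromatization of 1,3-bis(silyloxy)dienes with β-oxygenated acryloyl chlorides or 3-silyloxy enones, which gives 2,4-dihydroxybenzoates and salicylates. The carbocycle closes in the 6-endo-trig mode by C–C bond formation, the enone double bond lying inside the new ring. No stereocentre survives, since the sp3 centres of the adduct are erased on aromatization. Two selectivities are needed: the orientation of the union, secured because the most reactive electrophilic site (the acyl chloride carbon) meets the most nucleophilic diene terminus first, so that the methoxy carbon ends next to the acyl-derived carbon and the ester carbon next to the unsubstituted CH; and carbon versus oxygen ring closure (the latter would give a γ-pyrone), secured by the ketene acetal carbon nucleophile that persists under aprotic Lewis-acid conditions at low temperature.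

Step 3
Reactants: 5 methyl 2,4-dihydroxy-3-methoxybenzoate
Product: 6 methyl 2-hydroxy-3,4-dimethoxybenzoate
Conditions: MeI (1.1 equiv), K2CO3 (1.1 equiv), acetone, rt
Reagents that add atoms: iodomethane, CI
Why: Williamson etherification should be selective for the 4-OH, which is para to the ester, more acidic and not hydrogen-bonded, whereas the 2-OH is held in a chelate with the ester carbonyl.

Step 4
Reactants: 6 methyl 2-hydroxy-3,4-dimethoxybenzoate
Product: 7 6-(hydroxymethyl)-2,3-dimethoxyphenol
Conditions: LiAlH4 (2.5 equiv), THF, 0 °C to rt; then H2O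
Reagents that add atoms: none
Why: Hydride reduction of a salicylate ester with LiAlH4 is a standard route to salicyl alcohols, the phenoxide formed first being inert and the low temperature avoiding over-reduction to the cresol.

Step 5
Reactants: 8 N-(tert-butoxycarbonyl)-N-methylglycine
Product: 9 tert-butyl N-{2-[methoxy(methyl)amino]-2-oxoethyl}-N-methylcarbamate
Conditions: 1,1'-carbonyldiimidazole (1.1 equiv), CH2Cl2, rt; then MeNHOMe·HCl (1.2 equiv)
Reagents that add atoms: N,O-dimethylhydroxylamine hydrochloride, CNOC.Cl
Why: Weinreb amide formation through the acyl imidazolide is routine for N-Boc amino acids.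

Step 6
Reactants: 9 tert-butyl N-{2-[methoxy(methyl)amino]-2-oxoethyl}-N-methylcarbamate; 10 (4-methoxybenzyl)magnesium chloride
Product: 11 tert-butyl N-[3-(4-methoxyphenyl)-2-oxopropyl]-N-methylcarbamate
Conditions: THF, −10 °C to 0 °C; then aq. NH4Cl
Reagents that add atoms: none
Why: Weinreb ketone synthesis, in which the chelated tetrahedral adduct resists a second addition of the benzylic Grignard reagent and collapses to the ketone on work-up.

Step 7
Reactants: 11 tert-butyl N-[3-(4-methoxyphenyl)-2-oxopropyl]-N-methylcarbamate
Product: 13 4-(4-methoxybenzyl)-1-methyl-1H-imidazol-2-amine, via aminoketone hydrochloride 12 (not isolated)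
Conditions: 4 M HCl in dioxane, rt; then H2NCN (3 equiv), H2O/EtOH, NaOH to pH 4.5, 95 °C
Reagents that add atoms: cyanamide, NC#N; hydrogen chloride, Cl (the chloride is held only by intermediate 12)
Why: Acidolysis of the Boc group followed by cyanamide cyclocondensation of the α-(methylamino) ketone (guanylation of the secondary amine, then cyclodehydration onto the ketone) is the established Marckwald-type route to 1-methyl-2-aminoimidazoles and places the N-methyl group next to the unsubstituted C5.

Step 8
Reactants: 7 6-(hydroxymethyl)-2,3-dimethoxyphenol; 13 4-(4-methoxybenzyl)-1-methyl-1H-imidazol-2-amine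
Product: 15 6-{[2-amino-4-(4-methoxybenzyl)-1-methyl-1H-imidazol-5-yl]methyl}-2,3-dimethoxyphenol, via o-quinone methide 14 (not isolated)
Conditions: CF3CO2H (1.0 equiv), (CF3)2CHOH, 40 °C; 13 in excess (1.5 equiv), slow addition of 7
Reagents that add atoms: none
Why: Friedel–Crafts-type benzylation, in which the salicyl alcohol ionizes to an o-quinone methide (benzylic cation stabilized by the para-methoxy and ortho-hydroxy groups) that is trapped at C5, the only free and enamine-like ring carbon of the 2-aminoimidazole, as in known acid-mediated C-alkylations and hydroxyalkylations of 2-aminoimidazoles, N-benzylation being reversible under these conditions.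

Step 9
Reactants: 15 6-{[2-amino-4-(4-methoxybenzyl)-1-methyl-1H-imidazol-5-yl]methyl}-2,3-dimethoxyphenol; 16 1-methylimidazolidine-2,4,5-trione
Product: 18 4-({5-[(2-hydroxy-3,4-dimethoxyphenyl)methyl]-4-[(4-methoxyphenyl)methyl]-1-methyl-1H-imidazol-2-yl}amino)-1-methyl-1H-imidazole-2,5-dione, via O-silylated parabanic acid 17 (not isolated)
Conditions: 16, MeC(OSiMe3)=NSiMe3, MeCN, reflux; then 15, toluene, reflux
Reagents that add atoms: N,O-bis(trimethylsilyl)acetamide, CC(=N[Si](C)(C)C)O[Si](C)(C)C (its silyl group is carried only by intermediate 17)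
Why: Condensation of the 2-amino group with O-silylated 1-methylparabanic acid, the established naamine-to-naamidine conversion, should occur at C4 of the trione (the carbonyl activated as silyl imidate) and tolerates a free phenol, which is silylated only transiently.

Step 10
Reactants: 18 4-({5-[(2-hydroxy-3,4-dimethoxyphenyl)methyl]-4-[(4-methoxyphenyl)methyl]-1-methyl-1H-imidazol-2-yl}amino)-1-methyl-1H-imidazole-2,5-dione
Product: 19 naamidine F
Conditions: ON(SO3K)2 (Fremy's salt, 2.5 equiv), KH2PO4, H2O/acetone, rt
Reagents that add atoms: potassium nitrosodisulfonate, [K+].[K+].[O]N(S(=O)(=O)[O-])S(=O)(=O)[O-]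
Why: Teuber oxidation, in which one equivalent of ON(SO3K)2 abstracts the phenolic hydrogen and a second delivers oxygen to the free para position (C1 of the quinone), should give the p-quinone under neutral buffered conditions that leave the anisyl ring and the acylated aminoimidazole untouched.

**Compound list**

1 | methyl 4-methoxy-3-oxobutanoate (methyl 4-methoxyacetoacetate) | COCC(=O)CC(=O)OC | starting material
2 | 1,4-dimethoxy-1,3-bis(trimethylsilyloxy)buta-1,3-diene (drawn as the 1E,3Z isomer; any isomer mixture serves) | CO/C=C(\O[Si](C)(C)C)/C=C(\OC)O[Si](C)(C)C | intermediate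
3 | (E)-3-ethoxyprop-2-enoyl chloride | CCO/C=C/C(Cl)=O | starting material
4 | (6E)-7-ethoxy-1,4-dimethoxy-1-(trimethylsilyloxy)hepta-1,6-diene-3,5-dione (not isolated; C4 racemic, lost on aromatization) | CCO/C=C/C(=O)C(OC)C(=O)/C=C(\OC)O[Si](C)(C)C | intermediate
5 | methyl 2,4-dihydroxy-3-methoxybenzoate | COC(=O)c1ccc(O)c(OC)c1O | intermediate
6 | methyl 2-hydroxy-3,4-dimethoxybenzoate | COC(=O)c1ccc(OC)c(OC)c1O | intermediate
7 | 6-(hydroxymethyl)-2,3-dimethoxyphenol | OCc1ccc(OC)c(OC)c1O | intermediate
8 | N-(tert-butoxycarbonyl)-N-methylglycine (Boc-sarcosine) | CN(CC(=O)O)C(=O)OC(C)(C)C | starting material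
9 | tert-butyl N-{2-[methoxy(methyl)amino]-2-oxoethyl}-N-methylcarbamate | CON(C)C(=O)CN(C)C(=O)OC(C)(C)C | intermediate
10 | (4-methoxybenzyl)magnesium chloride (solution in THF) | COc1ccc(C[Mg]Cl)cc1 | starting material
11 | tert-butyl N-[3-(4-methoxyphenyl)-2-oxopropyl]-N-methylcarbamate | COc1ccc(CC(=O)CN(C)C(=O)OC(C)(C)C)cc1 | intermediate
12 | 1-(4-methoxyphenyl)-3-(methylamino)propan-2-one hydrochloride (not isolated) | CNCC(=O)Cc1ccc(OC)cc1.Cl | intermediate
13 | 4-(4-methoxybenzyl)-1-methyl-1H-imidazol-2-amine | Cn1cc(Cc2ccc(OC)cc2)nc1N | intermediate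
14 | 2,3-dimethoxy-6-methylidenecyclohexa-2,4-dien-1-one (o-quinone methide, not isolated) | C=C1C=CC(OC)=C(OC)C1=O | intermediate
15 | 6-{[2-amino-4-(4-methoxybenzyl)-1-methyl-1H-imidazol-5-yl]methyl}-2,3-dimethoxyphenol | Cn1c(N)nc(Cc2ccc(OC)cc2)c1Cc3ccc(OC)c(OC)c3O | intermediate
16 | 1-methylimidazolidine-2,4,5-trione (1-methylparabanic acid) | CN1C(=O)NC(=O)C1=O | starting material
17 | 1-methyl-4-(trimethylsilyloxy)-1H-imidazole-2,5-dione (not isolated) | CN1C(=O)N=C(O[Si](C)(C)C)C1=O | intermediate
18 | 4-({5-[(2-hydroxy-3,4-dimethoxyphenyl)methyl]-4-[(4-methoxyphenyl)methyl]-1-methyl-1H-imidazol-2-yl}amino)-1-methyl-1H-imidazole-2,5-dione | Cn1c(NC2=NC(=O)N(C)C2=O)nc(Cc3ccc(OC)cc3)c1Cc4ccc(OC)c(OC)c4O | intermediate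
19 | naamidine F, 2,3-dimethoxy-5-({4-[(4-methoxyphenyl)methyl]-1-methyl-2-[(1-methyl-2,5-dioxo-2,5-dihydro-1H-imidazol-4-yl)amino]-1H-imidazol-5-yl}methyl)cyclohexa-2,5-diene-1,4-dione | COC1=C(OC)C(=O)C(Cc2c(Cc3ccc(OC)cc3)nc(NC3=NC(=O)N(C)C3=O)n2C)=CC1=O | target

**Step count and risks**

Total step count: 10. Longest linear sequence: 7 steps (steps 1, 2, 3, 4, 8, 9, 10); the imidazole branch (steps 5, 6, 7) joins at step 8.

The three steps most likely to fail:

Step 2. What may go wrong is ring closure through oxygen instead of carbon (pyranone formation), or Lewis-acid-induced oligomerization of the ethoxyvinyl unit before the second bond forms. The fallback sets out from 1 and 3 and returns at 5; it separates the two bond formations and runs them under anionic control. Acid chloride 3 is converted with MeNHOMe·HCl and pyridine into the Weinreb amide (E)-3-ethoxy-N-methoxy-N-methylprop-2-enamide F1. The dianion of 1 (NaH, then n-BuLi, THF, −78 °C) is acylated at its terminal carbon by F1 to give methyl (E)-7-ethoxy-4-methoxy-3,5-dioxohept-6-enoate F2. Base-mediated intramolecular Michael addition–elimination with aldol-type aromatization (DBU or NaOMe, MeOH) should then close the ring to 5.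

Step 8. What may go wrong is competing N-benzylation at the amidine nitrogens, and self-condensation of the benzylic cation with the electron-rich ring of a second molecule of 7. The fallback sets out from 7 and 13 and returns at 15; it uses a carbonyl addition followed by reduction. Oxidation of 7 with MnO2 should give 2-hydroxy-3,4-dimethoxybenzaldehyde F3. Hydroxyalkylation of 13 at C5 with this aldehyde (a known reaction of 2-aminoimidazoles; MeOH/H2O, 50 °C) should give the racemic carbinol [2-amino-4-(4-methoxybenzyl)-1-methyl-1H-imidazol-5-yl](2-hydroxy-3,4-dimethoxyphenyl)methanol F4. Ionic hydrogenation (Et3SiH, CF3CO2H) should remove the benzylic hydroxyl and give 15.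

Step 10. What may go wrong is unselective oxidation (attack of the nitroxyl at the acylated aminoimidazole or at the benzylic positions) or stalling at the phenoxyl stage. The fallback sets out from 18 and returns at 19; it is a two-electron hypervalent-iodine oxidation through an isolable intermediate. PhI(OAc)2 (2.2 equiv) in MeOH should convert the para-unsubstituted phenol into the p-quinone monoketal 4-({5-[(4,5,6,6-tetramethoxy-3-oxocyclohexa-1,4-dien-1-yl)methyl]-4-[(4-methoxyphenyl)methyl]-1-methyl-1H-imidazol-2-yl}amino)-1-methyl-1H-imidazole-2,5-dione F5, which dilute aqueous acid (TsOH, acetone/H2O) should hydrolyse to 19.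

**Further compounds**

F1 | step 2 | (E)-3-ethoxy-N-methoxy-N-methylprop-2-enamide | CCO/C=C/C(=O)N(C)OC
F2 | step 2 | methyl (E)-7-ethoxy-4-methoxy-3,5-dioxohept-6-enoate | CCO/C=C/C(=O)C(OC)C(=O)CC(=O)OC
F3 | step 8 | 2-hydroxy-3,4-dimethoxybenzaldehyde | O=Cc1ccc(OC)c(OC)c1O
F4 | step 8 | [2-amino-4-(4-methoxybenzyl)-1-methyl-1H-imidazol-5-yl](2-hydroxy-3,4-dimethoxyphenyl)methanol (racemic) | Cn1c(N)nc(Cc2ccc(OC)cc2)c1C(O)c3ccc(OC)c(OC)c3O
F5 | step 10 | 4-({5-[(4,5,6,6-tetramethoxy-3-oxocyclohexa-1,4-dien-1-yl)methyl]-4-[(4-methoxyphenyl)methyl]-1-methyl-1H-imidazol-2-yl}amino)-1-methyl-1H-imidazole-2,5-dione | COC1=C(OC)C(OC)(OC)C=C(Cc2c(Cc3ccc(OC)cc3)nc(NC4=NC(=O)N(C)C4=O)n2C)C1=O
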